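**Plan**

1. Retrosynthesis cuts, in order: the ketal and acetal C–O bonds on the ring and the C3–O bond of the carbinol (C3–OH ⇒ C3–Bpin); then the C3–C4 bond between the heptyl chain and the carbinol carbon; then C2–C3; last the aryl C–CHO bond and one ring C–O bond, back to 2,6-dimethyl-1,4-benzoquinone.
2. Forward: the bought quinone ring is made 1,2,4-trioxygenated, the two adjacent oxygens are tied into a 1,3-benzodioxole ring, the hydroxyl between the two methyl groups is acetylated, and the last ring CH is formylated and masked as a dioxolane.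
3. The acetate methyl (chain C2) is then homologated to a racemic C3(H)(Cl)Bpin, C4–C10 are joined at C3, boron is exchanged for oxygen, and one acid step removes both acetals.
4. Enabling feature: C3, the only stereocentre, is a secondary carbinol carbon between C2H2 and C4H2. With Bpin in place of OH and a chloride on the same carbon it gives a planar, boron-stabilised radical, so both enantiomers of the chloride can converge on one configuration. The ester oxygen sits on ring carbon C1 between the methyl-bearing ring carbons C2 and C6, which keeps the aryl acetate enolate alive and shields the ester carbonyl.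
5. Stereochemistry: (R) at C3 comes from the chiral nickel–diamine catalyst in the enantioconvergent alkyl–alkyl coupling and is carried over by stereoretentive C–B to C–O oxidation.

Key step: step 8

Remark: the sense of induction of the nickel–diamine catalyst on this β-(aryloxycarbonyl) α-chloroboronate is not known; the ligand enantiomer that furnishes 14 in a pilot run (oxidation to 15, Mosher ester analysis) is the one used.

Step 1
Reactants: 1 2,6-dimethyl-1,4-benzoquinone
Product: 2 3,5-dimethylbenzene-1,2,4-triyl triacetate
Conditions: Ac2O, H2SO4 (cat.), 0 °C → rt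
Reagents that add atoms: acetic anhydride, CC(=O)OC(C)=O
Why: Thiele–Winter acetoxylation; acid-activated conjugate addition of acetate to one of the two symmetry-equivalent unsubstituted ring carbons, then aromatisation and O-acetylation, should give the 1,2,4-trioxygenated ring without regiochemical ambiguity.

Step 2
Reactants: 2 3,5-dimethylbenzene-1,2,4-triyl triacetate
Product: 4 2,2,4,6-tetramethyl-1,3-benzodioxol-5-ol, via free triol 3 (not isolated)
Conditions: HCl (cat.), MeOH, reflux, Ar; evaporate; then Me2C(OMe)2, TsOH·H2O (cat.), toluene, reflux (MeOH removed over 4 Å MS)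
Reagents that add atoms: 2,2-dimethoxypropane, COC(C)(C)OC
Why: Acid methanolysis frees the oxidation-prone triol without base, and ketalisation (transacetalisation) can close the five-membered benzodioxole ring only across the two adjacent hydroxyls, leaving the hydroxyl between the two methyl groups free.

Step 3
Reactants: 4 2,2,4,6-tetramethyl-1,3-benzodioxol-5-ol
Product: 5 2,2,4,6-tetramethyl-1,3-benzodioxol-5-yl acetate
Conditions: Ac2O, Et3N, DMAP (cat.), CH2Cl2, rt
Reagents that add atoms: acetic anhydride, CC(=O)OC(C)=O
Why: DMAP-catalysed acylation is routine for di-ortho-substituted phenols and installs the two carbons that become C1 and C2 of the side chain.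

Step 4
Reactants: 5 2,2,4,6-tetramethyl-1,3-benzodioxol-5-yl acetate
Product: 6 7-formyl-2,2,4,6-tetramethyl-1,3-benzodioxol-5-yl acetate
Conditions: Cl2CHOMe, SnCl4, CH2Cl2, −20 → 0 °C; then ice–water
Reagents that add atoms: dichloromethyl methyl ether, COC(Cl)Cl; water, O
Why: Rieche formylation; the ring has a single free CH, activated by the ortho ring oxygen and by an ortho and a para methyl group, so electrophilic substitution can give only this aldehyde, and SnCl4 at low temperature is chosen to spare the ketal.

Step 5
Reactants: 6 7-formyl-2,2,4,6-tetramethyl-1,3-benzodioxol-5-yl acetate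
Product: 7 7-(1,3-dioxolan-2-yl)-2,2,4,6-tetramethyl-1,3-benzodioxol-5-yl acetate
Conditions: (TMSOCH2)2, TMSOTf (cat.), CH2Cl2, −78 → −20 °C; pyridine quench
Reagents that add atoms: 1,2-bis(trimethylsilyloxy)ethane, C[Si](C)(C)OCCO[Si](C)(C)C
Why: Noyori acetalisation masks the aldehyde against the amide base, the enolate, the organozinc and the later oxidant under conditions that should leave the aryl acetate and the catechol ketal untouched, and the dioxolane is removed later in the same acid step as the ketal.

Step 6
Reactants: 7 7-(1,3-dioxolan-2-yl)-2,2,4,6-tetramethyl-1,3-benzodioxol-5-yl acetate; 8 2-(dichloromethyl)-4,4,5,5-tetramethyl-1,3,2-dioxaborolane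
Product: 11 7-(1,3-dioxolan-2-yl)-2,2,4,6-tetramethyl-1,3-benzodioxol-5-yl (±)-3-chloro-3-(4,4,5,5-tetramethyl-1,3,2-dioxaborolan-2-yl)propanoate, via lithium enolate 9 (not isolated), via lithium borate complex 10 (not isolated)
Conditions: LDA (1.0 equiv, commercial solution), THF, −78 °C; then 8 (1.1 equiv), −78 °C → rt; pH 7 buffer
Reagents that add atoms: none
Why: Matteson homologation with an ester enolate as nucleophile; the two ortho methyl groups should keep the aryl acetate enolate intact at −78 °C, it adds to boron, and 1,2-migration of the CH2CO2Ar group with loss of chloride forms C2–C3, the chloride being wanted racemic so that no stereocontrol is needed.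

Step 7
Reactants: 12 1-bromoheptane
Product: 13 heptylzinc bromide (titrated solution in DMA)
Conditions: Zn dust, I2 (cat.), DMA, 70 °C
Reagents that add atoms: zinc, [Zn]
Why: Direct insertion of iodine-activated zinc into a primary alkyl bromide in DMA is the standard preparation of alkylzinc halides for Negishi couplings.

Step 8
Reactants: 11 racemic α-chloroboronate (name as in step 6); 13 heptylzinc bromide
Product: 14 7-(1,3-dioxolan-2-yl)-2,2,4,6-tetramethyl-1,3-benzodioxol-5-yl (R)-3-(4,4,5,5-tetramethyl-1,3,2-dioxaborolan-2-yl)decanoate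
Conditions: NiBr2·diglyme (10 mol %), C2-symmetric N,N′-dimethyl-1,2-diphenylethane-1,2-diamine (13 mol %, enantiomer giving the (R)-boronate), 13 (1.8 equiv), THF/DMA, 0 °C
Reagents that add atoms: none
Why: The chiral diamine–nickel catalyst is expected to abstract chlorine from either enantiomer of 11 to give the same planar C3 radical, stabilised by the empty p orbital of boron, which is captured by the heptyl–nickel species formed by transmetalation from 13 and reductively eliminates with formation of the C3–C4 bond. The closest known reaction type is the nickel/chiral-diamine-catalysed enantioconvergent Negishi alkyl–alkyl coupling of racemic α-chloroboronates with primary alkylzinc reagents. No ring is closed. The new C3 stereocentre is set by the catalyst alone, at the radical-capture and reductive-elimination stage, so the racemic chloride should be funnelled into the (R)-boronate, whose configuration is carried into the carbinol in step 9. The step needs enantioconvergence, cross-coupling in preference to loss of HCl or β-hydride elimination towards the conjugated β-boryl acrylate, and tolerance of the aryl ester; the Bpin group supplies the radical stabilisation and the contrast with the CH2 substituent that the catalyst reads, the two ortho methyl groups shield the ester carbonyl from the weakly nucleophilic alkylzinc, and the aldehyde is masked as the dioxolane.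

Step 9
Reactants: 14 aryl (R)-3-(pinacolatoboryl)decanoate (name as in step 8)
Product: 15 7-(1,3-dioxolan-2-yl)-2,2,4,6-tetramethyl-1,3-benzodioxol-5-yl (R)-3-hydroxydecanoate
Conditions: NaBO3·4H2O, THF/H2O (1:1), 0 °C → rt
Reagents that add atoms: sodium perborate (used as the tetrahydrate), [Na+].[O-]OB=O
Why: Perborate oxidation of a secondary alkyl pinacol boronate proceeds by 1,2-migration of carbon from boron to oxygen with retention, so (R)-C–B should become (R)-C–OH, and the mild, weakly basic medium is chosen for the hindered but base-sensitive aryl ester while catechol and aldehyde are still masked.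

Step 10
Reactants: 15 protected (R)-3-hydroxydecanoate (name as in step 9)
Product: 16 Penicipurate A, 3-formyl-4,5-dihydroxy-2,6-dimethylphenyl (R)-3-hydroxydecanoate
Conditions: TFA/H2O (9:1), 0 °C → rt; evaporate; brief aq. NaHCO3 wash
Reagents that add atoms: water, O
Why: Aqueous TFA should hydrolyse both the electron-rich aryl dioxolane and the catechol isopropylidene ketal (the standard removal of catechol acetonides), while the hindered aryl ester and the β-hydroxy ester stereocentre are not expected to suffer in acid at room temperature.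

**Compound list**

1 | 2,6-dimethyl-1,4-benzoquinone | CC1=CC(=O)C=C(C)C1=O | starting material
2 | 3,5-dimethylbenzene-1,2,4-triyl triacetate | CC(=O)Oc1cc(C)c(OC(C)=O)c(C)c1OC(C)=O | intermediate
3 | 3,5-dimethylbenzene-1,2,4-triol (not isolated) | Cc1cc(O)c(O)c(C)c1O | intermediate
4 | 2,2,4,6-tetramethyl-1,3-benzodioxol-5-ol | Cc1cc2OC(C)(C)Oc2c(C)c1O | intermediate
5 | 2,2,4,6-tetramethyl-1,3-benzodioxol-5-yl acetate | CC(=O)Oc1c(C)cc2OC(C)(C)Oc2c1C | intermediate
6 | 7-formyl-2,2,4,6-tetramethyl-1,3-benzodioxol-5-yl acetate | CC(=O)Oc1c(C)c(C=O)c2OC(C)(C)Oc2c1C | intermediate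
7 | 7-(1,3-dioxolan-2-yl)-2,2,4,6-tetramethyl-1,3-benzodioxol-5-yl acetate | CC(=O)Oc1c(C)c(C3OCCO3)c2OC(C)(C)Oc2c1C | intermediate
8 | 2-(dichloromethyl)-4,4,5,5-tetramethyl-1,3,2-dioxaborolane | ClC(Cl)B1OC(C)(C)C(C)(C)O1 | starting material
9 | lithium enolate of 7 (not isolated) | [Li]OC(=C)Oc1c(C)c(C3OCCO3)c2OC(C)(C)Oc2c1C | intermediate
10 | lithium (dichloromethyl)(aryloxycarbonylmethyl)(pinacolato)borate (not isolated) | [Li+].ClC(Cl)[B-]1(CC(=O)Oc2c(C)c(C5OCCO5)c3OC(C)(C)Oc3c2C)OC(C)(C)C(C)(C)O1 | intermediate
11 | 7-(1,3-dioxolan-2-yl)-2,2,4,6-tetramethyl-1,3-benzodioxol-5-yl (±)-3-chloro-3-(4,4,5,5-tetramethyl-1,3,2-dioxaborolan-2-yl)propanoate (racemic) | ClC(CC(=O)Oc1c(C)c(C3OCCO3)c2OC(C)(C)Oc2c1C)B1OC(C)(C)C(C)(C)O1 | intermediate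
12 | 1-bromoheptane | CCCCCCCBr | starting material
13 | heptylzinc bromide | CCCCCCC[Zn]Br | intermediate
14 | 7-(1,3-dioxolan-2-yl)-2,2,4,6-tetramethyl-1,3-benzodioxol-5-yl (R)-3-(4,4,5,5-tetramethyl-1,3,2-dioxaborolan-2-yl)decanoate | CCCCCCC[C@@H](B1OC(C)(C)C(C)(C)O1)CC(=O)Oc1c(C)c(C3OCCO3)c2OC(C)(C)Oc2c1C | intermediate
15 | 7-(1,3-dioxolan-2-yl)-2,2,4,6-tetramethyl-1,3-benzodioxol-5-yl (R)-3-hydroxydecanoate | CCCCCCC[C@@H](O)CC(=O)Oc1c(C)c(C3OCCO3)c2OC(C)(C)Oc2c1C | intermediate
16 | Penicipurate A, 3-formyl-4,5-dihydroxy-2,6-dimethylphenyl (R)-3-hydroxydecanoate | CCCCCCC[C@@H](O)CC(=O)Oc1c(C)c(O)c(O)c(C=O)c1C | target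

**Totals**

Total step count: 10. Longest linear sequence: 9 steps (steps 1–6, 8, 9, 10); step 7 is a one-step side branch.

**Steps most likely to fail**

Step 6. The aryl acetate enolate may collapse to ketene and phenoxide before it is trapped on boron, or base may strip HCl from the product to give the conjugated β-boryl acrylate. The fallback moves the enolate chemistry and the enantioconvergent coupling to a robust tert-butyl ester and attaches the arene afterwards; it sets out from 8, 13 and 7 and comes back at 14. tert-Butyl acetate is deprotonated with LDA and combined with 8 to give tert-butyl (±)-3-chloro-3-(4,4,5,5-tetramethyl-1,3,2-dioxaborolan-2-yl)propanoate F1. Nickel–diamine coupling of F1 with 13 under the conditions of step 8, the ligand enantiomer being chosen for the (R) product, should give tert-butyl (R)-3-(4,4,5,5-tetramethyl-1,3,2-dioxaborolan-2-yl)decanoate F2. TFA in CH2Cl2 removes the tert-butyl group to give (R)-3-(4,4,5,5-tetramethyl-1,3,2-dioxaborolan-2-yl)decanoic acid F3. In parallel, 7 is deacetylated (K2CO3, MeOH, 0 °C, Ar) to 7-(1,3-dioxolan-2-yl)-2,2,4,6-tetramethyl-1,3-benzodioxol-5-ol F4. Steglich esterification of F3 with F4 (DCC, DMAP, CH2Cl2) gives 14.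

Step 8. The nickel alkyl may undergo β-hydride elimination, or the chloride may be lost as HCl, towards the β-boryl acrylate; enantiodiscrimination may also be eroded if the β-ester carbonyl coordinates boron or nickel. The fallback sets C3 by asymmetric reduction instead of by C–C coupling; it sets out from 7 and comes back at 15. Compound 7 is converted with LDA (2 equiv, THF, −78 °C) into enolate 9, and crossed Claisen acylation with octanoyl chloride gives 7-(1,3-dioxolan-2-yl)-2,2,4,6-tetramethyl-1,3-benzodioxol-5-yl 3-oxodecanoate F5. Noyori asymmetric hydrogenation of F5 (Ru–(R)-BINAP, H2, EtOH/CH2Cl2), with the usual sense for β-keto esters, should give the (R)-alcohol 15.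

Step 4. The Lewis acid may open the isopropylidene ketal, or substitution at the crowded last ring position may be too slow. The fallback replaces electrophilic formylation by halogenation and metalation; it sets out from 4 and comes back at 6. Bromination of 4 with NBS (MeCN, 0 °C) at the only free ring position gives 7-bromo-2,2,4,6-tetramethyl-1,3-benzodioxol-5-ol F6. Deprotonation and bromine–lithium exchange (n-BuLi, 2.2 equiv, THF, −78 °C) followed by DMF gives 6-hydroxy-2,2,5,7-tetramethyl-1,3-benzodioxole-4-carbaldehyde F7. Acetylation of F7 (Ac2O, Et3N, DMAP) gives 6.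

**Further compounds**

F1 | step 6 | tert-butyl (±)-3-chloro-3-(4,4,5,5-tetramethyl-1,3,2-dioxaborolan-2-yl)propanoate | CC(C)(C)OC(=O)CC(Cl)B1OC(C)(C)C(C)(C)O1
F2 | step 6 | tert-butyl (R)-3-(4,4,5,5-tetramethyl-1,3,2-dioxaborolan-2-yl)decanoate | CCCCCCC[C@@H](B1OC(C)(C)C(C)(C)O1)CC(=O)OC(C)(C)C
F3 | step 6 | (R)-3-(4,4,5,5-tetramethyl-1,3,2-dioxaborolan-2-yl)decanoic acid | CCCCCCC[C@@H](B1OC(C)(C)C(C)(C)O1)CC(=O)O
F4 | step 6 | 7-(1,3-dioxolan-2-yl)-2,2,4,6-tetramethyl-1,3-benzodioxol-5-ol | Oc1c(C)c(C3OCCO3)c2OC(C)(C)Oc2c1C
F5 | step 8 | 7-(1,3-dioxolan-2-yl)-2,2,4,6-tetramethyl-1,3-benzodioxol-5-yl 3-oxodecanoate | CCCCCCCC(=O)CC(=O)Oc1c(C)c(C3OCCO3)c2OC(C)(C)Oc2c1C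
F6 | step 4 | 7-bromo-2,2,4,6-tetramethyl-1,3-benzodioxol-5-ol | Cc1c(Br)c2OC(C)(C)Oc2c(C)c1O
F7 | step 4 | 6-hydroxy-2,2,5,7-tetramethyl-1,3-benzodioxole-4-carbaldehyde | Cc1c(C=O)c2OC(C)(C)Oc2c(C)c1O
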